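**Retrosynthetic overview**
- The last step is a hydrogenation that saturates an isopropenyl group and frees the phenol. The five- and seven-membered rings form together, as the second ring event, by acid-triggered transannular C1–C5 bond formation in a ten-membered cis-4,5-epoxygermacr-1(10)-ene 8-ester.
- That ester comes from the 6,8-diol and O-benzylvanillic acid.
- The ten-membered ring is the first ring event. It forms by C6–C7 closure of an acyclic farnesane chain, in which a Z-allylboronate (C12–B) adds to the C6 epoxy aldehyde. This is the bond and polarity of the farnesyl 1,10-closure. A second boron on C8 becomes the C8 oxygen.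
- The bis(boronate) comes from enantioselective 1,4-diboration of a terminal diene. The chain is nerol (C10) plus 2-methylbut-1-en-3-yne (C5), joined at C8–C9. The Z-alkene of nerol gives the cis-oxirane that is needed for 4-OH trans to H5.

Atom labels C1–C15 are germacrane/guaiane numbers: C6 is the carbinol carbon of nerol, C4=C5 its Z-alkene and C1=C10 its distal alkene.

The hand of the ligand needed in step 4 is not assigned in advance.

**Route**

Step 1
Reactants: 1 nerol
Product: 2 (2R,3S)-2,3-epoxynerol (cis-oxirane)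
Conditions: Ti(OiPr)4 (5 mol%), D-(−)-diethyl tartrate (7 mol%), tBuOOH, 4 Å MS, CH2Cl2, −20 °C
Reagents that add atoms: tert-butyl hydroperoxide, CC(C)(C)OO
Why: Sharpless asymmetric epoxidation: only the allylic alcohol binds the Ti(OiPr)4/tartrate complex, so only C4=C5 reacts, D-(−)-tartrate delivers oxygen to the face that gives (2R,3S), and the Z geometry is carried stereospecifically into a cis-oxirane (C4 and C5 set).

Step 2
Reactants: 2 (2R,3S)-2,3-epoxynerol
Product: 3 [(2R,3S)-3-(3-chloro-4-methylpent-4-en-1-yl)-3-methyloxiran-2-yl]methanol (both C–Cl epimers)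
Conditions: NCS (1.1 equiv), PhSeCl (10 mol%), CH2Cl2, 23 °C
Reagents that add atoms: N-chlorosuccinimide, O=C1CCC(=O)N1Cl
Why: Selenium-catalysed ene-type allylic chlorination of the only remaining alkene moves the double bond to the chain end and puts a leaving group on C1, and the new C–Cl centre is a mixture that step 3 erases.

Step 3
Reactants: 3 allylic chloride; 4 2-methylbut-1-en-3-yne
Product: 6 [(2R,3S)-3-[(3E,6E)-4,8-dimethylnona-3,6,8-trien-1-yl]-3-methyloxiran-2-yl]methanol, via dienylboronate 5 (not isolated)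
Conditions: 4, HBpin (1.1 equiv), Cp2Zr(H)Cl (10 mol%), Et3N (10 mol%), neat, sealed tube, 60 °C; then 3, Pd(PPh3)4 (5 mol%), K3PO4 (aq), THF, 50 °C
Reagents that add atoms: pinacolborane, B1OC(C)(C)C(C)(C)O1 (its boryl group is carried by 5 only)
Why: Zirconium-catalysed syn-hydroboration of the alkyne gives the E-dienylboronate, and the Suzuki–Miyaura allyl–alkenyl coupling runs through the syn-π-allylpalladium complex with reductive elimination at the unhindered CH2 terminus (C9), which gives the linear skipped triene with the E C1=C10 alkene.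

Step 4
Reactants: 6 trienyl epoxy alcohol
Product: 7 [(2R,3S)-3-[(3E,6S,7Z)-4,8-dimethyl-6,9-bis(4,4,5,5-tetramethyl-1,3,2-dioxaborolan-2-yl)nona-3,7-dien-1-yl]-3-methyloxiran-2-yl]methanol
Conditions: B2pin2 (1.05 equiv), Pt(dba)3 (3 mol%), the enantiomer of 3,5-xylyl-TADDOL phenylphosphonite (6 mol%) that gives the 8S boronate, THF, 60 °C
Reagents that add atoms: bis(pinacolato)diboron, CC1(C)OB(OC1(C)C)B1OC(C)(C)C(C)(C)O1
Why: Enantioselective platinum-catalysed 1,4-diboration of a 1,3-diene: only the s-cis conjugated diene reacts (the isolated trisubstituted alkene and the oxirane are untouched), 1,4-addition gives the Z-alkene, and the chiral phosphonite sets the C8–B centre that later becomes C8–O.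

Step 5
Reactants: 7 bis(boronate) epoxy alcohol
Product: 10 (1(10)E,4S,5R,6R,7R,8S)-4,5-epoxygermacra-1(10),11-diene-6,8-diol, via epoxy aldehyde bis(boronate) 8 (not isolated), via ten-membered borate boronate 9 (not isolated)
Conditions: Dess–Martin periodinane (1.3 equiv), CH2Cl2 (0.05 M), 0 °C, 30 min, filter through a short pad; dilute into toluene (2 mM), 80 °C, 36 h; concentrate; 30% H2O2, 3 M NaOH, THF, 0 °C
Reagents that add atoms: hydrogen peroxide, OO
Why: Proposed new method: the oxidation unmasks the C6 aldehyde and the primary Z-allylboronate closes the ten-membered ring by intramolecular allylboration through a closed Zimmerman–Traxler chair (C7 attacks C6 with transposition to the isopropenyl group), where the Z geometry makes C8 axial and gives the required C6-OH/C8 syn relation, allylic 1,3-strain puts H8 in the alkene plane so that C7 reacts on the face away from the bulky C8–Bpin group with the tether on the aldehyde side, this pairing is also the Felkin–Anh face of the epoxy aldehyde (C5–O anti to C7, matched), the absence of any Lewis acid keeps the C1=C10 alkene from starting a six-ring ene reaction, and peroxide replaces boron at C8 by OH with retention; the closest known reactions are intramolecular allylborations to medium rings and diene diboration/allylboration/oxidation sequences.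

Step 6
Reactants: 10 epoxygermacradiene diol; 11 4-(benzyloxy)-3-methoxybenzoic acid
Product: 12 (1(10)E,4S,5R,6R,7S,8S)-4,5-epoxy-6-hydroxygermacra-1(10),11-dien-8-yl 4-(benzyloxy)-3-methoxybenzoate
Conditions: 11 (1.05 equiv), DCC (1.1 equiv), DMAP (20 mol%), CH2Cl2, 0 to 23 °C
Reagents that add atoms: none
Why: Steglich esterification: C8–OH has a CH2 neighbour and reacts ahead of C6–OH, which sits between the oxirane carbon and C7 and is hydrogen-bonded to the oxirane oxygen, and no stereocentre is touched.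

Step 7
Reactants: 12 epoxygermacradienyl ester
Product: 13 (4S,5S,6R,7S,8S)-4,6-dihydroxyguaia-1(10),11-dien-8-yl 4-(benzyloxy)-3-methoxybenzoate
Conditions: p-TsOH·H2O (10 mol%), CH2Cl2, 23 °C
Reagents that add atoms: none
Why: Acid-catalysed transannular epoxide–alkene cyclisation of the parthenolide-to-micheliolide type: C1 of the facing E-alkene opens the protonated oxirane at C5 with inversion while C4 keeps its oxygen, so the cis-oxirane gives 4-OH trans to H5 (C5 set, C4 retained), and the C10 cation loses H1 (Zaitsev) to give the tetrasubstituted C1=C10 alkene.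

Step 8
Reactants: 13 benzyl-protected guaiadiene ester
Product: 14 (4S,5S,6R,7S,8S)-4,6-dihydroxyguai-1(10)-en-8-yl 4-hydroxy-3-methoxybenzoate (target)
Conditions: H2 (1 atm), 10% Pd/C, EtOAc, 23 °C
Reagents that add atoms: none
Why: Heterogeneous hydrogenation saturates the 1,1-disubstituted isopropenyl group and hydrogenolyses the benzyl ether in one operation, while the hindered tetrasubstituted alkene and the aryl ester do not react, and no stereocentre is formed.

**Compound list**
1 | nerol, (2Z)-3,7-dimethylocta-2,6-dien-1-ol | CC(C)=CCC/C(C)=C\CO | starting material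
2 | [(2R,3S)-3-methyl-3-(4-methylpent-3-en-1-yl)oxiran-2-yl]methanol (cis-oxirane) | OC[C@H]1O[C@@]1(C)CCC=C(C)C | intermediate
3 | [(2R,3S)-3-(3-chloro-4-methylpent-4-en-1-yl)-3-methyloxiran-2-yl]methanol (both C–Cl epimers) | OC[C@H]1O[C@@]1(C)CCC(Cl)C(C)=C | intermediate
4 | 2-methylbut-1-en-3-yne | C=C(C)C#C | starting material
5 | 2-[(1E)-3-methylbuta-1,3-dien-1-yl]-4,4,5,5-tetramethyl-1,3,2-dioxaborolane | C=C(C)/C=C/B1OC(C)(C)C(C)(C)O1 | intermediate
6 | [(2R,3S)-3-[(3E,6E)-4,8-dimethylnona-3,6,8-trien-1-yl]-3-methyloxiran-2-yl]methanol | OC[C@H]1O[C@@]1(C)CC/C=C(\C)C/C=C/C(C)=C | intermediate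
7 | [(2R,3S)-3-[(3E,6S,7Z)-4,8-dimethyl-6,9-bis(pinacolboryl)nona-3,7-dien-1-yl]-3-methyloxiran-2-yl]methanol | OC[C@H]1O[C@@]1(C)CC/C=C(\C)C[C@H](B2OC(C)(C)C(C)(C)O2)/C=C(/C)CB3OC(C)(C)C(C)(C)O3 | intermediate
8 | (2S,3S)-3-[(3E,6S,7Z)-4,8-dimethyl-6,9-bis(pinacolboryl)nona-3,7-dien-1-yl]-3-methyloxirane-2-carbaldehyde | O=C[C@H]1O[C@@]1(C)CC/C=C(\C)C[C@H](B2OC(C)(C)C(C)(C)O2)/C=C(/C)CB3OC(C)(C)C(C)(C)O3 | intermediate
9 | (1(10)E,4S,5R,6R,7S,8S)-4,5-epoxy-6-(pinacolboryloxy)-8-(pinacolboryl)germacra-1(10),11-diene | C/C1=C\CC[C@]2(C)O[C@@H]2[C@H](OB3OC(C)(C)C(C)(C)O3)[C@H](C(C)=C)[C@@H](B3OC(C)(C)C(C)(C)O3)C1 | intermediate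
10 | (1(10)E,4S,5R,6R,7R,8S)-4,5-epoxygermacra-1(10),11-diene-6,8-diol (cis-oxirane; 6β-OH; 7β-isopropenyl; 8α-OH) | C/C1=C\CC[C@]2(C)O[C@@H]2[C@H](O)[C@H](C(C)=C)[C@@H](O)C1 | intermediate
11 | 4-(benzyloxy)-3-methoxybenzoic acid | COc1cc(C(=O)O)ccc1OCc1ccccc1 | starting material
12 | (1(10)E,4S,5R,6R,7S,8S)-4,5-epoxy-6-hydroxygermacra-1(10),11-dien-8-yl 4-(benzyloxy)-3-methoxybenzoate | C/C1=C\CC[C@]2(C)O[C@@H]2[C@H](O)[C@H](C(C)=C)[C@@H](OC(=O)c2ccc(OCc3ccccc3)c(OC)c2)C1 | intermediate
13 | (4S,5S,6R,7S,8S)-4,6-dihydroxyguaia-1(10),11-dien-8-yl 4-(benzyloxy)-3-methoxybenzoate | COc1cc(C(=O)O[C@H]2CC(C)=C3CC[C@](C)(O)[C@@H]3[C@H](O)[C@@H]2C(C)=C)ccc1OCc1ccccc1 | intermediate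
14 | (3S,3aS,4R,5S,6S)-3,4-dihydroxy-3,8-dimethyl-5-(propan-2-yl)-1,2,3,3a,4,5,6,7-octahydroazulen-6-yl 4-hydroxy-3-methoxybenzoate (CNP0299353.1) | COc1cc(C(=O)O[C@H]2CC(C)=C3CC[C@](C)(O)[C@@H]3[C@H](O)[C@@H]2C(C)C)ccc1O | target

**Totals**
- Total step count: 8.
- Longest linear sequence: 8 steps (1 to 14).

**Steps most likely to fail**

**Step 5.** A pinacol allylboronate may close the ten-membered ring too slowly against oligomerisation, or it may react through the C8 boron. The fallback sets out from 7 and comes back at 10. It replaces boron with a far more reactive allylindium made by umpolung of a π-allyl complex of palladium.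
- Silylate 7 (TBSCl, imidazole) to silyl ether F1.
- Oxidise both C–B bonds (H2O2, NaOH) to Z-enediol F2.
- Close the diol with 1,1'-carbonyldiimidazole to the seven-membered cyclic carbonate F3.
- Remove silicon (HF·pyridine) to give epoxy alcohol F4.
- Oxidise with Dess–Martin periodinane to epoxy aldehyde F5.
- Add F5 slowly to Pd(PPh3)4 and InI in THF.

Zerovalent palladium ionises the carbonate and CO2 is lost. Monovalent indium then turns the π-allyl alkoxide into a chelated Z-allylindium alkoxide, which forms C6–C7 irreversibly and gives 10 after work-up.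

**Step 7.** The C10 cation may be trapped by the isopropenyl group or may give alkene isomers. The fallback sets out from 12 and comes back at 14. It removes the competing π-nucleophile before the cation is made.
- Hydrogenate only the 1,1-disubstituted alkene of 12 (H2, RhCl(PPh3)3, benzene) to isopropyl epoxide F10.
- Cyclise with p-TsOH·H2O to benzyl ether F11.
- Hydrogenolyse (H2, 10% Pd/C) to 14.

**Step 6.** The two secondary hydroxyls may not be told apart. The fallback sets out from 9 and comes back at 13. It uses the fact that C8 is still carbon-bound boron when C6 already carries oxygen.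
- Stop step 5 before the peroxide. Aqueous work-up of 9 gives hydroxy boronate F6.
- TESOTf with 2,6-lutidine gives silyl ether F7.
- H2O2 with NaOH gives the C8 alcohol F8.
- DCC and DMAP with 11 give ester F9.
- The p-TsOH·H2O treatment in moist CH2Cl2 then removes the TES group and cyclises in the same flask to 13.

**Further compounds**
F1 | step 5 | TBS ether of bis(boronate) 7 | CC(C)(C)[Si](C)(C)OC[C@H]1O[C@@]1(C)CC/C=C(\C)C[C@H](B2OC(C)(C)C(C)(C)O2)/C=C(/C)CB3OC(C)(C)C(C)(C)O3
F2 | step 5 | C6-O-TBS (7Z)-ene-8,12-diol | CC(C)(C)[Si](C)(C)OC[C@H]1O[C@@]1(C)CC/C=C(\C)C[C@H](O)/C=C(/C)CO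
F3 | step 5 | C6-O-TBS 8,12-cyclic carbonate (4,7-dihydro-1,3-dioxepin-2-one) | CC(C)(C)[Si](C)(C)OC[C@H]1O[C@@]1(C)CC/C=C(\C)C[C@H]2C=C(C)COC(=O)O2
F4 | step 5 | epoxy alcohol carrying the 8,12-cyclic carbonate | OC[C@H]1O[C@@]1(C)CC/C=C(\C)C[C@H]2C=C(C)COC(=O)O2
F5 | step 5 | epoxy aldehyde carrying the 8,12-cyclic carbonate | O=C[C@H]1O[C@@]1(C)CC/C=C(\C)C[C@H]2C=C(C)COC(=O)O2
F6 | step 6 | 4,5-epoxy-8-(pinacolboryl)germacra-1(10),11-dien-6-ol | C/C1=C\CC[C@]2(C)O[C@@H]2[C@H](O)[C@H](C(C)=C)[C@@H](B3OC(C)(C)C(C)(C)O3)C1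
F7 | step 6 | 6-O-TES ether of F6 | C/C1=C\CC[C@]2(C)O[C@@H]2[C@H](O[Si](CC)(CC)CC)[C@H](C(C)=C)[C@@H](B3OC(C)(C)C(C)(C)O3)C1
F8 | step 6 | 6-O-TES 4,5-epoxygermacra-1(10),11-dien-8-ol | C/C1=C\CC[C@]2(C)O[C@@H]2[C@H](O[Si](CC)(CC)CC)[C@H](C(C)=C)[C@@H](O)C1
F9 | step 6 | 6-O-TES 8-O-(4-benzyloxy-3-methoxybenzoyl) epoxygermacradiene | C/C1=C\CC[C@]2(C)O[C@@H]2[C@H](O[Si](CC)(CC)CC)[C@H](C(C)=C)[C@@H](OC(=O)c2ccc(OCc3ccccc3)c(OC)c2)C1
F10 | step 7 | 4,5-epoxy-6-hydroxygermacr-1(10)-en-8-yl 4-(benzyloxy)-3-methoxybenzoate | C/C1=C\CC[C@]2(C)O[C@@H]2[C@H](O)[C@H](C(C)C)[C@@H](OC(=O)c2ccc(OCc3ccccc3)c(OC)c2)C1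
F11 | step 7 | 4,6-dihydroxyguai-1(10)-en-8-yl 4-(benzyloxy)-3-methoxybenzoate | COc1cc(C(=O)O[C@H]2CC(C)=C3CC[C@](C)(O)[C@@H]3[C@H](O)[C@@H]2C(C)C)ccc1OCc1ccccc1
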